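## Retrosynthetic overview
1. Remove the C7 hydroxyl (Rubottom oxidation, then C7 equilibration). Open the ring D lactone back to a spiro-cyclobutanone, using a desymmetrising Baeyer–Villiger oxidation that fixes C13.
2. The spiro-cyclobutanone comes from dichloroketene [2+2] on an exocyclic enol ether. Ring C (oxolane, O–C13 bond) comes from 5-exo-dig closure of a tertiary alkynol.
3. Ring B is cut at C9–C10, a ketyl–enone closure of an open-chain ene-yne-dione. This sets C9, C10 and C5 from C8.
4. C8–C9 is cut by an enantioselective carbene-catalysed Stetter union of β-damascone (ring A, 13 C) and pent-4-ynal (5 C). This sets C8, the first stereocentre.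
5. Ring order: A (bought), then B, then C, then D (four-membered first, then expanded to the lactone).

Assumption: labdane numbering (C1–C20) is used for positions, pent-4-ynal is taken as a catalogue chemical, and for each chiral catalyst the antipode that gives the drawn isomer is used (both antipodes are accessible; one test run decides).

## Route

**Step 1**
Reactants: 1 (E)-β-damascone; 2 pent-4-ynal
Product: 3 (3R)-3-methyl-1-(2,6,6-trimethylcyclohex-1-en-1-yl)oct-7-yne-1,4-dione
Conditions: 2 (1.5 equiv, syringe pump), 7-fluoro-5-isopropyl-2-(pentafluorophenyl)-6,7-dihydro-5H-pyrrolo[2,1-c][1,2,4]triazol-2-ium tetrafluoroborate (15 mol %, single enantiomer), iPr2NEt (15 mol %), catechol (30 mol %), t-AmOH, 0 °C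
Reagents that add atoms: none
Why: Proposed new method: an enantioselective intermolecular Stetter reaction of an enolisable aliphatic aldehyde with a plain β-alkyl enone has not been shown; the carbene adds to 2, catechol-relayed proton transfer makes the aldehyde carbon an acyl anion equivalent, this attacks the only accessible acceptor carbon of 1 (C8 of the crotonyl unit, since the tetrasubstituted ring alkene is shielded and twisted out of conjugation) on its Re face because the isopropyl group and the fluorine-locked ring pucker close the other quadrant while catechol hydrogen-bonds the enone oxygen, and irreversible proton transfer with carbene release gives the 1,4-diketone with C8 (R) under a base too weak to enolise it; the closest known reactions are the carbene-catalysed asymmetric Stetter additions of aliphatic aldehydes to nitroalkenes and the racemic thiazolium Stetter reaction of aliphatic aldehydes with enones.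

**Step 2**
Reactants: 3 (3R)-ene-yne-dione
Product: 4 (3R,4R,4aS,8aS)-4-(but-3-yn-1-yl)-4-hydroxy-3,4a,8,8-tetramethyloctahydronaphthalen-1(2H)-one
Conditions: SmI2 (2.5 equiv), HMPA (10 equiv), t-BuOH (2.2 equiv), THF, −78 → 0 °C, slow addition of 3
Reagents that add atoms: none
Why: Samarium diiodide ketyl–olefin (ketone–enone) reductive cyclisation in which the C9 ketyl adds 6-endo to the polarity-matched β-carbon C10 through a chair-like transition state with the C8 methyl equatorial (the other face needs a syn-diaxial Me/Me contact), the butynyl chain equatorial and the metal-bound oxygen on the open α face, after which the trivalent samarium enolate is protonated at C5 from the α face, giving C10 (S), C9 (R) and C5 (S), the trans-decalone also being the thermodynamic isomer.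

**Step 3**
Reactants: 4 alkynol
Product: 5 (1R,2R,4aS,8aS)-2,5,5,8a-tetramethyl-5'-methylideneoctahydrospiro[naphthalene-1,2'-oxolan]-4-one
Conditions: Ag2CO3 (10 mol %), toluene, 80 °C, dark; filtration through basic Al2O3
Reagents that add atoms: none
Why: Silver-catalysed 5-exo-dig cycloisomerisation (intramolecular hydroalkoxylation) of a 4-alkyn-1-ol, helped by the compression at fully substituted C9 and kept at the exocyclic enol ether by the basic carbonate; no new stereocentre is formed and C9 keeps its C–O bond.

**Step 4**
Reactants: 5 exocyclic enol ether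
Product: 7 spiro-cyclobutanone (cyclobutan-3-one spiro-fused at C13 of the oxolane), via dichlorocyclobutanone 6 (not isolated)
Conditions: Cl3CCOCl (2 equiv), Zn–Cu couple (6 equiv), Et2O–DME, 0 °C → rt; then NH4Cl-saturated MeOH, rt, same flask
Reagents that add atoms: trichloroacetyl chloride ClC(Cl)(Cl)C(Cl)=O
Why: Ketene–enol ether [2+2] cycloaddition in which the ketene carbonyl carbon bonds to the nucleophilic =CH2 and CCl2 bonds to the oxygen-bearing C13, followed by zinc dechlorination that makes the two arms on C13 identical, so the facial selectivity of the cycloaddition does not matter and the hindered C6 ketone is untouched.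

**Step 5**
Reactants: 7 spiro-cyclobutanone
Product: 8 (13R)-6-oxo-9α,13-epoxylabdan-15,16-olide
Conditions: 3,3'-di(pyren-1-yl)-1,1'-binaphthyl-2,2'-diyl hydrogen phosphate (10 mol %, single enantiomer selected for the 13R lactone), 30 % aq. H2O2 (1.5 equiv), CHCl3, −40 °C
Reagents that add atoms: hydrogen peroxide OO
Why: Organocatalytic desymmetrising Baeyer–Villiger oxidation in which only the strained cyclobutanone reacts at −40 °C (the C6 cyclohexanone is inert) and the chiral phosphate, bound to the Criegee adduct, lets the CH2 on the C8/C17 side migrate to oxygen, which makes that carbon C16 and sets C13 (R).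

**Step 6**
Reactants: 8 7-deoxy lactone
Product: 12 (13R)-7β-hydroxy-6-oxo-9α,13-epoxylabdan-15,16-olide (target CNP0291402.1), via silyl enol ether 9 (not isolated), via 7α-silyloxy ketone 10 (not isolated), via 7α-hydroxy ketone 11 (not isolated)
Conditions: TMSOTf (1.3 equiv), Et3N (2 equiv), CH2Cl2, 0 °C; crude: mCPBA (1.1 equiv), CH2Cl2, −20 °C; 1 M HCl, THF, 0 °C; DBU (0.3 equiv), MeOH, rt
Reagents that add atoms: 3-chloroperbenzoic acid OOC(=O)c1cccc(Cl)c1 (O at C7); trimethylsilyl triflate C[Si](C)(C)OS(=O)(=O)C(F)(F)F (Me3Si only in 9 and 10)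
Why: Rubottom oxidation in which soft enolisation takes the ketone towards C7 (a C5=C6 enol ether would clash with the C4 methyls, and the lactone with its neopentyl α-CH2 needs harsher conditions), the peracid attacks the α face away from the two axial β-methyls to give the 7α-oxygen, and mild base epimerisation through the enediol moves the hydroxyl from the axial site (1,3-diaxial to the C9 oxygen) to the equatorial 7β site, C7 (R), under conditions too weak for retro-oxa-Michael opening at C13.

## Compound list
1 | (E)-β-damascone, (E)-1-(2,6,6-trimethylcyclohex-1-en-1-yl)but-2-en-1-one | C/C=C/C(=O)C1=C(C)CCCC1(C)C | starting material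
2 | pent-4-ynal | C#CCCC=O | starting material
3 | (3R)-3-methyl-1-(2,6,6-trimethylcyclohex-1-en-1-yl)oct-7-yne-1,4-dione | C#CCCC(=O)[C@H](C)CC(=O)C1=C(C)CCCC1(C)C | intermediate
4 | (3R,4R,4aS,8aS)-4-(but-3-yn-1-yl)-4-hydroxy-3,4a,8,8-tetramethyloctahydronaphthalen-1(2H)-one (trans-decalone; 6-oxo, 8α-Me, 9α-OH, 9β-butynyl, 10β-Me, 5α-H) | C[C@@H]1CC(=O)[C@H]2C(C)(C)CCC[C@]2(C)[C@@]1(O)CCC#C | intermediate
5 | (1R,2R,4aS,8aS)-2,5,5,8a-tetramethyl-5'-methylideneoctahydrospiro[naphthalene-1,2'-oxolan]-4-one (9α-O oxolane, exocyclic C13=CH2) | C[C@@H]1CC(=O)[C@H]2C(C)(C)CCC[C@]2(C)[C@@]12CCC(=C)O2 | intermediate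
6 | 2,2-dichlorocyclobutan-1-one spiro-fused through its C3 to C13 of the oxolane of 5 (CCl2 bonded to C13; mixture of C13 epimers) | C[C@@H]1CC(=O)[C@H]2C(C)(C)CCC[C@]2(C)[C@@]12CCC1(CC(=O)C1(Cl)Cl)O2 | intermediate (not isolated)
7 | cyclobutan-1-one spiro-fused through its C3 to C13 of the oxolane (C13 carries two identical CH2 arms) | C[C@@H]1CC(=O)[C@H]2C(C)(C)CCC[C@]2(C)[C@@]12CCC1(CC(=O)C1)O2 | intermediate
8 | (13R)-6-oxo-9α,13-epoxylabdan-15,16-olide (C15 = lactone carbonyl, C16 = OCH2 on the C8 side) | C[C@@H]1CC(=O)[C@H]2C(C)(C)CCC[C@]2(C)[C@@]12CC[C@@]1(COC(=O)C1)O2 | intermediate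
9 | C6=C7 trimethylsilyl enol ether of 8 | C[C@@H]1C=C(O[Si](C)(C)C)[C@H]2C(C)(C)CCC[C@]2(C)[C@@]12CC[C@@]1(COC(=O)C1)O2 | intermediate (not isolated)
10 | 7α-(trimethylsilyloxy) derivative of 8 | C[C@@H]1[C@H](O[Si](C)(C)C)C(=O)[C@H]2C(C)(C)CCC[C@]2(C)[C@@]12CC[C@@]1(COC(=O)C1)O2 | intermediate (not isolated)
11 | (13R)-7α-hydroxy-6-oxo-9α,13-epoxylabdan-15,16-olide (7-epimer of the target) | C[C@@H]1[C@H](O)C(=O)[C@H]2C(C)(C)CCC[C@]2(C)[C@@]12CC[C@@]1(COC(=O)C1)O2 | intermediate (not isolated)
12 | (5S,7R,8R,9R,10S,13R)-7β-hydroxy-6-oxo-9α,13-epoxylabdan-15,16-olide | C[C@@H]1[C@@H](O)C(=O)[C@H]2C(C)(C)CCC[C@]2(C)[C@@]12CC[C@@]1(COC(=O)C1)O2 | target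

## Step count and risks
Total step count: 6. Longest linear sequence: 6 (1 → 3 → 4 → 5 → 7 → 8 → 12).

**First risk: step 1, the proposed new Stetter reaction.**
- Acyloin or aldol self-reaction of 2 may outrun addition to the β-methyl enone, and the enantioselectivity is unproven.
- The fallback uses known chemistry, sets out from 1 and comes back at 3.
- 5-Iodopent-1-yne and AgNO2 in Et2O give 5-nitropent-1-yne F1.
- A bifunctional 9-epi-aminoquinidine 3,5-bis(trifluoromethyl)phenyl thiourea (10 mol %, toluene, rt) catalyses the asymmetric Michael addition of F1 to 1. This gives the γ-nitro ketone F2 with C8 (R), as a mixture at the nitro carbon that is erased next.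
- A Nef reaction with TiCl3 in NH4OAc-buffered aqueous THF turns F2 into 3.

**Second risk: step 2.**
- The 6-endo closure onto a tetrasubstituted, twisted enone may be slower than plain reduction of the C9 ketone or of the enone.
- The C9 epimer ratio is not secured by precedent.
- The fallback changes how the C9 radical is made. It sets out from 3 and comes back at 4.
- Kinetic deprotonation at the unhindered C11 methylene (LDA, Et3SiCl internal quench, THF, −78 °C) gives the C9=C11 triethylsilyl enol ether F3.
- Hydrogen-atom-transfer reductive olefin coupling (Fe(acac)3 30 mol %, PhSiH3, EtOH, 60 °C) places H on C11. The resulting α-silyloxy C9 radical closes onto C10 to give the 9α-silyl ether F4.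
- TBAF in THF frees 4.

**Third risk: step 5.**
- The phosphoric acid may not discriminate well between the two remote diastereotopic CH2 groups, giving a C13 mixture.
- The fallback lets chlorine, not a catalyst, decide which carbon migrates. It sets out from 6, now isolated after the first stage of step 4, and comes back at 8.
- Chromatography separates the C13 epimers of 6. The one kept is the dichlorocyclobutanone epimer F5, with CCl2 on the C1/C10 side and CH2 on the C8 side.
- mCPBA in CH2Cl2 gives, by exclusive migration of the unchlorinated CH2, the α,α-dichlorolactone F6.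
- Zn–Cu couple in NH4Cl-saturated MeOH dechlorinates F6 to 8.

## Further compounds
F1 | step 1 | 5-nitropent-1-yne | C#CCCC[N+](=O)[O-]
F2 | step 1 | (3R)-3-methyl-4-nitro-1-(2,6,6-trimethylcyclohex-1-en-1-yl)oct-7-yn-1-one (mixture at C4) | C#CCCC([N+](=O)[O-])[C@H](C)CC(=O)C1=C(C)CCCC1(C)C
F3 | step 2 | (3R)-3-methyl-4-(triethylsilyloxy)-1-(2,6,6-trimethylcyclohex-1-en-1-yl)oct-4-en-7-yn-1-one | C#CCC=C(O[Si](CC)(CC)CC)[C@H](C)CC(=O)C1=C(C)CCCC1(C)C
F4 | step 2 | 9-O-triethylsilyl ether of 4 | C[C@@H]1CC(=O)[C@H]2C(C)(C)CCC[C@]2(C)[C@@]1(O[Si](CC)(CC)CC)CCC#C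
F5 | step 5 | single C13 epimer of 6 with CCl2 on the C1/C10 side | C[C@@H]1CC(=O)[C@H]2C(C)(C)CCC[C@]2(C)[C@@]12CC[C@@]1(CC(=O)C1(Cl)Cl)O2
F6 | step 5 | 14,14-dichloro derivative of 8 | C[C@@H]1CC(=O)[C@H]2C(C)(C)CCC[C@]2(C)[C@@]12CC[C@@]1(COC(=O)C1(Cl)Cl)O2
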